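**Plan**
Numbering: ring C1 (acyloxy CH), C2 (C=O), C3 (C–CH3, epoxide), C4 (epoxide CH), C5 (CH2), C6 (CH); chain C7 (spiro carbon), C14 (oxirane CH2), C8 (C=O), C9=C10, C11 (carbinol). C1–C7 are C2, C3, C4, C5, C6, C1 and the carboxyl carbon of (−)-shikimic acid; "β" is the face of the ring-epoxide oxygen.
Retrosynthetic cuts, in order: the C2 and C8 ketones back to carbinols; C8–C9 (alkenyl iodide plus aldehyde); the spiro-oxirane oxygen (asymmetric epoxidation of C7=C14); C7–C8 (hydroxymethylation of a 2-iodoalkene); the C1 ester; C7=C14 (C7 aldehyde to alkyne); C1–O and C6–H (hydroboration); last, C3–CH3 and C4–O of the ring epoxide.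
Forward: the carbocycle is the shikimate ring throughout; the ring epoxide closes in step 7; C1 and C6 are set in step 8; the chain grows at C7 (C14 in step 11, C8 in step 14, C9–C11 in step 18); the spiro-oxirane closes in step 15; both ketones are unveiled in step 20.
Enabling feature: the oxygen triad C2–C3–C4 of the target is the triol of shikimic acid, with the C4 oxygen trans to the face on which the C3 oxygen must sit. Oxidation at C3 therefore gives a ketone with a trans α-leaving group at C4 and a directing α′-silyloxy group at C2, on which methyl addition and closure of the C3–C4 oxirane can be merged.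
Stereochemistry: C4 (by inversion) and the controlling C2 centre come from shikimic acid; C3 from methyl addition anti to C2–OSi; C1 and C6 from syn hydroboration anti to C2–OSi; C7 from L-(+)-tartrate in the Ti(OiPr)4-catalysed epoxidation; C9=C10 (E) from syn hydrostannation.

Key step: step 7

Remark: C8 in 27 and 28 is carried as a mixture of epimers, which is immaterial because C8 ends as a carbonyl; every other stereocentre is carried as a single configuration.

Step 1
Reactants: 1 (−)-shikimic acid
Product: 3 methyl 3,4-O-isopropylidene shikimate, via methyl shikimate 2 (not isolated)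
Conditions: MeOH, CSA (cat.), reflux; then 2,2-dimethoxypropane, CSA (cat.), acetone, rt
Reagents that add atoms: methanol, CO; 2,2-dimethoxypropane, COC(C)(C)OC
Why: Fischer esterification followed by acid-catalysed transacetalisation, in which only the cis C2/C3 hydroxyls (shikimate O3/O4) can span a dioxolane, so the trans C4 hydroxyl stays free and no stereocentre is touched.

Step 2
Reactants: 3 methyl 3,4-O-isopropylidene shikimate
Product: 4 methyl 3,4-O-isopropylidene-5-O-methanesulfonylshikimate (C4 mesylate)
Conditions: MsCl, Et3N, DMAP (cat.), CH2Cl2, 0 °C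
Reagents that add atoms: methanesulfonyl chloride, CS(=O)(=O)Cl
Why: Sulfonylation of the only free hydroxyl takes place at oxygen with retention at C4 and installs the leaving group that this shikimate C–O bond will later give up with inversion.

Step 3
Reactants: 4 C4 mesylate ester
Product: 5 C7 allylic alcohol (CO2Me of 4 reduced to CH2OH; acetonide and mesylate kept)
Conditions: i-Bu2AlH, CH2Cl2, −78 °C
Reagents that add atoms: none
Why: 1,2-Reduction of the conjugated ester by i-Bu2AlH at low temperature stops at the allylic alcohol and leaves the secondary mesylate and the acetonide untouched.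

Step 4
Reactants: 5 C7 allylic alcohol
Product: 6 C2,C3,C7-triol C4-mesylate
Conditions: AcOH/H2O (4:1), 40 °C
Reagents that add atoms: none
Why: Acid-catalysed acetal hydrolysis frees the cis-diol, and the mesylate survives because no alkoxide that could displace it exists in the acidic medium.

Step 5
Reactants: 6 triol mesylate
Product: 7 C2,C7-bis(tert-butyldimethylsilyl) ether with free C3–OH and C4 mesylate
Conditions: TBSCl (2.1 equiv), imidazole, DMF, −20 → 0 °C
Reagents that add atoms: tert-butyldimethylsilyl chloride, CC(C)(C)[Si](C)(C)Cl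
Why: Regioselective silylation, in which the primary allylic C7–OH and then the allylic C2–OH react while the C3–OH, flanked by the silylated C2 and the sulfonylated C4, is slowest, the same order that gives 3,5-bis-silyl ethers from shikimate esters.

Step 6
Reactants: 7 bis-silyl ether alcohol
Product: 8 (2R,4R)-α-mesyloxy ketone (C3 ketone flanked by C2 β-OTBS and C4 α-OMs; C1=C6 alkene; C7 OTBS)
Conditions: Dess–Martin periodinane, NaHCO3, CH2Cl2, 0 °C → rt; used crude
Reagents that add atoms: none
Why: Dess–Martin oxidation of the single free secondary alcohol runs under buffered, non-basic conditions, which avoids enolisation of the aromatisation-prone β,γ-unsaturated ketone and keeps both neighbouring stereocentres.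

Step 7
Reactants: 8 (2R,4R)-α-mesyloxy ketone; 9 methylmagnesium bromide
Product: 11 (2R,3S,4S)-C3-methyl C3–C4 β-epoxide (C2 β-OTBS; C1=C6 alkene; C7 OTBS), via bromomagnesium C3-alkoxide 10 (not isolated)
Conditions: CeCl3 (anhydrous), MeMgBr (3 equiv), THF, −78 °C; then −78 °C → rt
Reagents that add atoms: none
Why: The CeCl3-modified methyl Grignard reagent adds to the C3 carbonyl and the tertiary alkoxide 10 then expels the C4 mesylate by intramolecular SN2 attack, so the C3–CH3 and C4–O bonds form and the ring epoxide closes in one flask; the closest known reaction type is the addition of organometallic reagents to α-sulfonyloxy or α-halo ketones with in situ epoxide closure. The oxirane closes in the 3-exo-tet mode once a ring flip has placed the C3 alkoxide and the C4 mesylate trans-diaxial. C3 is set by axial attack on the half-chair with the C2 silyloxy group pseudoaxial on the β face and the C4 mesylate equatorial, the arrangement shikimate derivatives adopt (O3 pseudoaxial, O5 equatorial), so methyl enters on the α face, where the sp2 C1 leaves the axial trajectory open, and the new C3 oxygen is β. C4 is set by inversion of the shikimate-derived C–O bond, which puts the epoxide oxygen on the β face at both carbons. The step needs facial selectivity and freedom from enolisation: the first rests on the bulky pseudoaxial C2 silyl ether and on coordination of the oxophilic cerium to carbonyl and sulfonate oxygens, which favours the equatorial mesylate, and the second on the low basicity of the cerium-modified reagent at −78 °C. Only the adduct with oxygen trans to the mesylate can cyclise, so an epimeric adduct would stay an open hydroxy mesylate and be removed by chromatography.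

Step 8
Reactants: 11 C3-methyl β-epoxide
Product: 13 (1S,2R,3S,4S,6S)-C1 alcohol (C1 α-OH; C6 β-CH2OTBS), via C1-alkylborane 12 (not isolated)
Conditions: BH3·THF, THF, 0 °C; then NaOH, H2O2, 0 °C → rt
Reagents that add atoms: hydrogen peroxide, OO
Why: Hydroboration–oxidation, in which borane adds syn to the trisubstituted C1=C6 alkene with boron at the less substituted C1 and from the α face, opposite the allylic C2 silyloxy group and the epoxide oxygen, so that C6–H and C1–B (then C1–OH, with retention) are both α and C7 is β.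

Step 9
Reactants: 13 C1 alcohol
Product: 14 C1,C7-diol (C2 OTBS kept)
Conditions: HF·pyridine, pyridine, THF, 0 °C
Reagents that add atoms: none
Why: Buffered HF·pyridine cleaves the unhindered primary silyl ether much faster than the secondary C2 silyl ether, which is shielded by the adjacent quaternary C3.

Step 10
Reactants: 14 C1,C7-diol
Product: 15 C1-hydroxy C7-aldehyde
Conditions: TEMPO (cat.), PhI(OAc)2, CH2Cl2, rt
Reagents that add atoms: none
Why: TEMPO (oxoammonium) oxidation is selective for the primary C7 alcohol over the hindered secondary C1 alcohol, and the neutral medium leaves the epimerisable C6 centre in its all-equatorial configuration.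

Step 11
Reactants: 15 C1-hydroxy C7-aldehyde
Product: 16 C7≡C14 terminal alkyne with free C1–OH
Conditions: dimethyl (1-diazo-2-oxopropyl)phosphonate, K2CO3, MeOH, 0 °C → rt
Reagents that add atoms: dimethyl (1-diazo-2-oxopropyl)phosphonate, CC(=O)C(=[N+]=[N-])P(=O)(OC)OC
Why: Ohira–Bestmann homologation turns the aldehyde into the terminal alkyne (C14 added) through a diazoalkene and an alkylidene carbene, and C6 already holds its substituent trans-diequatorial to the C1 hydroxyl, the stable arrangement, so the base cannot erode it.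

Step 12
Reactants: 16 terminal alkyne
Product: 18 2-iodoalkene (C7(I)=C14H2; free C1–OH), via C7-alkenylalane 17 (not isolated)
Conditions: Ni(dppp)Cl2 (3 mol %; dppp = 1,3-bis(diphenylphosphino)propane), i-Bu2AlH (2.3 equiv), THF, 0 °C → rt; then N-iodosuccinimide, −78 → 0 °C
Reagents that add atoms: N-iodosuccinimide, O=C1CCC(=O)N1I
Why: Ni-catalysed hydroalumination of a terminal alkyne with the dppp ligand places aluminium on the internal carbon (Markovnikov) while the C1 hydroxyl is masked in situ as its aluminium alkoxide, and iodinolysis of the C–Al bond gives the 2-iodo-1-alkene without the acidic iodide sources that would open the ring epoxide.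

Step 13
Reactants: 18 2-iodoalkene alcohol; 19 isovaleric anhydride
Product: 20 C1 isovalerate of the 2-iodoalkene
Conditions: DMAP, Et3N, CH2Cl2, rt
Reagents that add atoms: none
Why: DMAP-catalysed acyl transfer esterifies the only free hydroxyl (C1) with retention, and no strongly basic or hydridic reagent follows, so the ester can be carried to the end.

Step 14
Reactants: 20 iodoalkene ester
Product: 21 allylic alcohol (C7(=C14H2)–C8H2OH)
Conditions: Bu3SnCH2OH, Pd(PPh3)4 (cat.), 1,4-dioxane, 90 °C
Reagents that add atoms: (tributylstannyl)methanol, CCCC[Sn](CCCC)(CCCC)CO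
Why: Stille coupling of the alkenyl iodide with (tributylstannyl)methanol forms the C7–C8 bond and gives the 2-substituted allylic alcohol under neutral conditions that ester, silyl ether and epoxide tolerate.

Step 15
Reactants: 21 allylic alcohol
Product: 22 (7S)-epoxy alcohol (C7/C14 spiro-oxirane; C8H2OH)
Conditions: Ti(OiPr)4 (10 mol %), L-(+)-diethyl tartrate (12 mol %), t-BuOOH, 4 Å MS, CH2Cl2, −20 °C
Reagents that add atoms: tert-butyl hydroperoxide, CC(C)(C)OO
Why: Sharpless asymmetric epoxidation of a 2-substituted allylic alcohol, in which L-(+)-tartrate delivers oxygen to the face that gives the (S)-2-substituted glycidol, which is the C7 configuration of the target (descriptor R once C8 is a carbonyl), by reagent control that overrides the adjacent C6 centre.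

Step 16
Reactants: 22 epoxy alcohol
Product: 23 epoxy aldehyde (C8 aldehyde on the spiro-oxirane carbon C7)
Conditions: Dess–Martin periodinane, NaHCO3, CH2Cl2, 0 °C → rt
Reagents that add atoms: none
Why: Dess–Martin oxidation of the primary epoxy alcohol gives the α,α-disubstituted glycidic aldehyde, whose C7 bears no hydrogen and so cannot epimerise.

Step 17
Reactants: 24 2-methylbut-3-yn-2-ol
Product: 26 (E)-4-iodo-2-methylbut-3-en-2-ol, via E-alkenylstannane 25 (not isolated)
Conditions: Bu3SnH, Pd(PPh3)2Cl2 (cat.), THF, 0 °C; then I2, 0 °C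
Reagents that add atoms: iodine, II
Why: Pd-catalysed syn hydrostannation puts tin on the terminal carbon because the tertiary carbinol blocks the internal position, and tin–iodine exchange with retention gives the E-iodoalkene.

Step 18
Reactants: 23 epoxy aldehyde; 26 (E)-4-iodo-2-methylbut-3-en-2-ol
Product: 27 C8 allylic alcohol (C8 epimers; C9=C10 E; C11 tertiary OH; C2 OTBS)
Conditions: CrCl2, NiCl2 (cat.), DMSO, rt
Reagents that add atoms: none
Why: Nozaki–Hiyama–Kishi coupling, in which the alkenylchromium species formed from 26 adds only to the aldehyde and leaves the ester, both epoxides and the free tertiary alcohol alone, with retention of the E geometry and a new C8 carbinol whose configuration does not matter.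

Step 19
Reactants: 27 C8 allylic alcohol
Product: 28 C2,C8,C11-triol (C8 epimers)
Conditions: HF·pyridine, pyridine, THF, 0 °C → rt
Reagents that add atoms: none
Why: Fluoride-mediated cleavage of the remaining secondary silyl ether under buffered, weakly acidic conditions, which disfavour both C1-to-C2 acyl migration and opening of the two epoxides.

Step 20
Reactants: 28 triol
Product: 29 CNP0292003.1
Conditions: Dess–Martin periodinane (excess), NaHCO3, CH2Cl2, 0 °C → rt
Reagents that add atoms: none
Why: Dess–Martin oxidation converts both secondary carbinols (C2 and C8) into ketones in one operation while the tertiary C11 alcohol cannot react, and the buffered non-basic medium protects the C1 stereocentre next to the new C2 ketone.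

**Compound list**
1 | (−)-shikimic acid, (3R,4S,5R)-3,4,5-trihydroxycyclohex-1-ene-1-carboxylic acid | O=C(O)C1=C[C@@H](O)[C@@H](O)[C@H](O)C1 | starting material
2 | methyl shikimate | COC(=O)C1=C[C@@H](O)[C@@H](O)[C@H](O)C1 | intermediate
3 | methyl 3,4-O-isopropylidene shikimate (acetonide on the cis C2/C3 oxygens; C4–OH free) | COC(=O)C1=C[C@H]2OC(C)(C)O[C@H]2[C@H](O)C1 | intermediate
4 | methyl 3,4-O-isopropylidene-5-O-methanesulfonylshikimate (C4 mesylate) | COC(=O)C1=C[C@H]2OC(C)(C)O[C@H]2[C@H](OS(C)(=O)=O)C1 | intermediate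
5 | C7 allylic alcohol with C2/C3 acetonide and C4 mesylate | OCC1=C[C@H]2OC(C)(C)O[C@H]2[C@H](OS(C)(=O)=O)C1 | intermediate
6 | C2,C3,C7-triol C4-mesylate | OCC1=C[C@@H](O)[C@@H](O)[C@H](OS(C)(=O)=O)C1 | intermediate
7 | C2,C7-bis(tert-butyldimethylsilyl) ether, C3–OH free, C4 mesylate | CC(C)(C)[Si](C)(C)OCC1=C[C@@H](O[Si](C)(C)C(C)(C)C)[C@@H](O)[C@H](OS(C)(=O)=O)C1 | intermediate
8 | (2R,4R)-α-mesyloxy ketone: C3 ketone, C2 β-OTBS, C4 α-OMs, C1=C6 alkene, C7 OTBS | CC(C)(C)[Si](C)(C)OCC1=C[C@@H](O[Si](C)(C)C(C)(C)C)C(=O)[C@H](OS(C)(=O)=O)C1 | intermediate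
9 | methylmagnesium bromide | C[Mg]Br | starting material
10 | bromomagnesium C3-alkoxide (C3–O β, C3–CH3 α, C4–OMs α) | CC(C)(C)[Si](C)(C)OCC1=C[C@@H](O[Si](C)(C)C(C)(C)C)[C@@](C)(O[Mg]Br)[C@H](OS(C)(=O)=O)C1 | intermediate
11 | (2R,3S,4S)-C3-methyl C3–C4 β-epoxide with C2 β-OTBS, C1=C6 alkene and C7 OTBS | CC(C)(C)[Si](C)(C)OCC1=C[C@@H](O[Si](C)(C)C(C)(C)C)[C@@]2(C)O[C@H]2C1 | intermediate
12 | C1-alkylborane (BH2 on C1 α; H on C6 α) | B[C@@H]1[C@@H](O[Si](C)(C)C(C)(C)C)[C@@]2(C)O[C@H]2C[C@H]1CO[Si](C)(C)C(C)(C)C | intermediate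
13 | (1S,2R,3S,4S,6S)-C1 alcohol: C1 α-OH, C2 β-OTBS, β-epoxide, C6 β-CH2OTBS | O[C@@H]1[C@@H](O[Si](C)(C)C(C)(C)C)[C@@]2(C)O[C@H]2C[C@H]1CO[Si](C)(C)C(C)(C)C | intermediate
14 | C1,C7-diol (ring configuration as in 13) | O[C@@H]1[C@@H](O[Si](C)(C)C(C)(C)C)[C@@]2(C)O[C@H]2C[C@H]1CO | intermediate
15 | C1-hydroxy C7-aldehyde (ring configuration as in 13) | O[C@@H]1[C@@H](O[Si](C)(C)C(C)(C)C)[C@@]2(C)O[C@H]2C[C@H]1C=O | intermediate
16 | C7≡C14 terminal alkyne with free C1–OH | O[C@@H]1[C@@H](O[Si](C)(C)C(C)(C)C)[C@@]2(C)O[C@H]2C[C@H]1C#C | intermediate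
17 | C7-alkenylalane (diisobutylaluminium on C7 and on the C1 oxygen) | CC(C)C[Al](CC(C)C)O[C@@H]1[C@@H](O[Si](C)(C)C(C)(C)C)[C@@]2(C)O[C@H]2C[C@H]1C(=C)[Al](CC(C)C)CC(C)C | intermediate
18 | 2-iodoalkene: C7(I)=C14H2, free C1–OH | O[C@@H]1[C@@H](O[Si](C)(C)C(C)(C)C)[C@@]2(C)O[C@H]2C[C@H]1C(I)=C | intermediate
19 | isovaleric anhydride (3-methylbutanoic anhydride) | CC(C)CC(=O)OC(=O)CC(C)C | starting material
20 | C1 isovalerate of the 2-iodoalkene | CC(C)CC(=O)O[C@@H]1[C@@H](O[Si](C)(C)C(C)(C)C)[C@@]2(C)O[C@H]2C[C@H]1C(I)=C | intermediate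
21 | allylic alcohol: C7(=C14H2)–C8H2OH, C1 isovalerate, C2 OTBS | CC(C)CC(=O)O[C@@H]1[C@@H](O[Si](C)(C)C(C)(C)C)[C@@]2(C)O[C@H]2C[C@H]1C(=C)CO | intermediate
22 | (7S)-epoxy alcohol: C7/C14 spiro-oxirane bearing C8H2OH | CC(C)CC(=O)O[C@@H]1[C@@H](O[Si](C)(C)C(C)(C)C)[C@@]2(C)O[C@H]2C[C@H]1[C@]1(CO)CO1 | intermediate
23 | epoxy aldehyde: C8 aldehyde on the spiro-oxirane carbon C7 | CC(C)CC(=O)O[C@@H]1[C@@H](O[Si](C)(C)C(C)(C)C)[C@@]2(C)O[C@H]2C[C@H]1[C@]1(C=O)CO1 | intermediate
24 | 2-methylbut-3-yn-2-ol | C#CC(C)(C)O | starting material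
25 | (E)-2-methyl-4-(tributylstannyl)but-3-en-2-ol | CC(C)(O)/C=C/[Sn](CCCC)(CCCC)CCCC | intermediate
26 | (E)-4-iodo-2-methylbut-3-en-2-ol | CC(C)(O)/C=C/I | intermediate
27 | C8 allylic alcohol (C8 epimers), C9=C10 E, C11 tertiary OH, C2 OTBS | CC(C)CC(=O)O[C@@H]1[C@@H](O[Si](C)(C)C(C)(C)C)[C@@]2(C)O[C@H]2C[C@H]1[C@]1(C(O)/C=C/C(C)(C)O)CO1 | intermediate
28 | C2,C8,C11-triol (C8 epimers) | CC(C)CC(=O)O[C@@H]1[C@@H](O)[C@@]2(C)O[C@H]2C[C@H]1[C@]1(C(O)/C=C/C(C)(C)O)CO1 | intermediate
29 | CNP0292003.1, (1S,3S,4S,6R,7R) in the numbering above | CC(C)CC(=O)O[C@@H]1C(=O)[C@@]2(C)O[C@H]2C[C@H]1[C@]1(C(=O)/C=C/C(C)(C)O)CO1 | target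

**Step count**
Total: 20 steps. Longest linear sequence: 19 steps (steps 1–16 and 18–20, from 1 to 29); step 17 prepares the side-chain iodide 26.

**Steps most likely to fail**

Step 7. The methyl group may be delivered through the other half-chair (mesylate axial), anti to the sulfonate, which leaves a cis hydroxy mesylate that cannot cyclise; the ketone may also enolise and aromatise. The fallback sets out from 3 and returns at 11, and replaces the cascade by a chelation-controlled addition to an α-alkoxy ketone followed by separate sulfonylation and base-induced closure. The C4 hydroxyl of 3 would be protected with 4-methoxybenzyl trichloroacetimidate and catalytic CSA to give 4-methoxybenzyl ether F1. The operations of steps 3 to 6 (i-Bu2AlH; AcOH/H2O; TBSCl and imidazole; Dess–Martin periodinane) would then lead through allylic alcohol F2, triol F3 and bis-silyl ether F4 to α-alkoxy ketone F5. MeMgBr in CH2Cl2 at −78 °C would add under chelation control: magnesium bridges the C3 carbonyl and the C4 ether oxygen, which holds C4–O equatorial and C2–OSi pseudoaxial, so methyl should enter on the α face and give tertiary alcohol F6. DDQ would free diol F7, MsCl and Et3N would sulfonylate only the secondary C4 hydroxyl to give hydroxy mesylate F8, and K2CO3 in MeOH would close it to 11.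

Step 8. Borane may add on the β face or place boron at C6, and it may reductively open the trisubstituted epoxide. The fallback sets out from 11 and returns at 15, and brings the C1 oxygen in by conjugate borylation of an enal. HF·pyridine with pyridine would remove the primary silyl group of 11 to give allylic alcohol F9, and MnO2 would oxidise it to enal F10. Copper-catalysed conjugate borylation (CuCl, DPEphos, NaOt-Bu, B2pin2, MeOH, THF) should add boron to C1 anti to the C2 silyl ether, with protonation placing C6 in the all-equatorial arrangement, to give β-boryl aldehyde F11. NaBO3·4H2O would oxidise the C–B bond with retention to 15.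

Step 12. The aluminium hydride may attack the ring epoxide, or the Markovnikov selectivity may be incomplete. The fallback sets out from 16 and returns at 18, and uses a syn stannylcupration in place of the hydroalumination. Me3SnCu·SMe2 in THF with excess MeOH at −78 to −60 °C should add tin to the internal alkyne carbon, the alkenylcopper being protonated as it forms, to give 2-(trimethylstannyl)alkene F12. I2 in CH2Cl2 at 0 °C would exchange tin for iodine with retention and give 18.

**Further compounds**
F1 | step 7 | methyl 3,4-O-isopropylidene-5-O-(4-methoxybenzyl)shikimate | COC(=O)C1=C[C@H]2OC(C)(C)O[C@H]2[C@H](OCc3ccc(OC)cc3)C1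
F2 | step 7 | C7 allylic alcohol with C2/C3 acetonide and C4 4-methoxybenzyl ether | OCC1=C[C@H]2OC(C)(C)O[C@H]2[C@H](OCc3ccc(OC)cc3)C1
F3 | step 7 | C2,C3,C7-triol C4 4-methoxybenzyl ether | OCC1=C[C@@H](O)[C@@H](O)[C@H](OCc2ccc(OC)cc2)C1
F4 | step 7 | C2,C7-bis(tert-butyldimethylsilyl) ether, C3–OH free, C4 4-methoxybenzyl ether | CC(C)(C)[Si](C)(C)OCC1=C[C@@H](O[Si](C)(C)C(C)(C)C)[C@@H](O)[C@H](OCc2ccc(OC)cc2)C1
F5 | step 7 | C3 ketone with C2 β-OTBS and C4 α-(4-methoxybenzyloxy) | CC(C)(C)[Si](C)(C)OCC1=C[C@@H](O[Si](C)(C)C(C)(C)C)C(=O)[C@H](OCc2ccc(OC)cc2)C1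
F6 | step 7 | C3 tertiary alcohol (C3–OH β, C3–CH3 α) with C4 α-(4-methoxybenzyloxy) | CC(C)(C)[Si](C)(C)OCC1=C[C@@H](O[Si](C)(C)C(C)(C)C)[C@@](C)(O)[C@H](OCc2ccc(OC)cc2)C1
F7 | step 7 | trans C3,C4-diol (C3–OH β, C4–OH α) | CC(C)(C)[Si](C)(C)OCC1=C[C@@H](O[Si](C)(C)C(C)(C)C)[C@@](C)(O)[C@H](O)C1
F8 | step 7 | C3 tertiary alcohol C4 mesylate (trans) | CC(C)(C)[Si](C)(C)OCC1=C[C@@H](O[Si](C)(C)C(C)(C)C)[C@@](C)(O)[C@H](OS(C)(=O)=O)C1
F9 | step 8 | C7 allylic alcohol of the β-epoxide (C2 OTBS kept) | OCC1=C[C@@H](O[Si](C)(C)C(C)(C)C)[C@@]2(C)O[C@H]2C1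
F10 | step 8 | C7 enal (C1=C6–C7H=O) of the β-epoxide | O=CC1=C[C@@H](O[Si](C)(C)C(C)(C)C)[C@@]2(C)O[C@H]2C1
F11 | step 8 | C1 α-pinacolboryl C7-aldehyde | CC1(C)OB(OC1(C)C)[C@@H]1[C@@H](O[Si](C)(C)C(C)(C)C)[C@@]2(C)O[C@H]2C[C@H]1C=O
F12 | step 12 | 2-(trimethylstannyl)alkene: C7(SnMe3)=C14H2, free C1–OH | O[C@@H]1[C@@H](O[Si](C)(C)C(C)(C)C)[C@@]2(C)O[C@H]2C[C@H]1C(=C)[Sn](C)(C)C
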